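Readings and results stem from a simulated flask for an exercise; the scatter is artificial.

Reckon with x, the fraction of the charged X still left, and not with what has been made: the readings give x directly, and Z then follows from x with the clock dropped out.

| setting | epsilon | north-east | west |
|---|---|---|---|
| X | 0.20 M | 0.13 M | 0.13 M |
| temperature | 35 °C | 35 °C | 60 °C |
| remark | run made earlier |  |  |
| time |  | 15 h | 15 h |

epsilon run (percent of the X charged)

| time / h | Z / % | X / % |
|---|---|---|
| 0.167 | 2.5 | 80.0 |
| 0.500 | 6.4 | 54.9 |
| 0.833 | 9.0 | 42.1 |
| 1.33 | 11.6 | 30.1 |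
| 2.00 | 15.0 | 20.7 |
| 2.50 | 16.1 | 16.5 |
| 3.00 | 18.2 | 13.7 |

(readings scatter by 0.5 percentage points)

- percentages count the X that a species holds: one E counts as two
- the earlier runs do not show what temperature does; that part of a forecast is a guess

- which of the two there is more of at the end, counted by the X in each, north-east (E / Z)
- which of the two there is more of at the end, counted by the X in each, west (E / Z)
- amount of Z at the end, in percent of the X charged, north-east
- amount of Z at the end, in percent of the X charged, west

Take first the step X → Z by itself, first order with rate constant k. Then x decays like a discharging capacitor, and Z is whatever x has lost. The epsilon run refutes that picture: at 3.00 h it has lost 86.3% of its X and shows 18.2% of Z. The picture still yields k. Between 1.33 h and 3.00 h Z rises 6.6 percentage points at a mean x of 21.9%, which reads as k = 0.180 h⁻¹. Over 15 h this step by itself gives north-east 93.3% of Z.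

Now add one more step, X lost in pairs to E, at a rate that goes with [X] squared. The loss becomes k x (1 + r x), where r is the pair route's loss of X over the single route's at the start, a selectivity factor that scales with the charge. Each lost X then becomes Z with share 1/(1 + r x), and integrating over x gives Z = ln((1 + r)/(1 + r x))/r. The last epsilon reading, solved by repeated substitution, goes 10.9, 8.59, 8.15, a reading that carries the scatter of 0.5 points. Scaled to the north-east charge, r = 5.30, the start ratio. At x = 0 the yield is ln(1 + r)/r, which brings north-east down to 34.7%.

The rest is the clock. With e = exp(−kt), x = e/(1 + r(1 − e)), so north-east keeps 1.12% of X at 15 h. This reckoning then commits to Z = 33.7%, with E, taken as the remainder, ahead at 65.2%. For west the same formula stands, but no reading gives r at that temperature.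

The forecast gives north-east 33% of Z with E ahead, slightly below this reckoning, from a ratio of 5.4. For west it gives 38% with E ahead, from a ratio of 4, guessing that “the first-order route gains modestly”.

North-east ends at 32.7% of Z against 48.2% of E, so the larger of the two there is E. West ends at 67.8% of Z against 1.13% of E, so the larger of the two there is Z.

    2 X → E (k = 9.08 × 10⁻⁴ M⁻¹ s⁻¹, Ea = 53.0 kJ mol⁻¹)
    X → Z (k = 4.69 × 10⁻⁵ s⁻¹, Ea = 107 kJ mol⁻¹)
    E → L (k = 2.27 × 10⁻⁶ s⁻¹, Ea = 112 kJ mol⁻¹)
    X + E → J (k = 2.23 × 10⁻⁴ M⁻¹ s⁻¹, Ea = 61.0 kJ mol⁻¹)
    2 X → Q (k = 1.30 × 10⁻⁷ M⁻¹ s⁻¹, Ea = 94.0 kJ mol⁻¹)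
    (constants at 35 °C)

West holds 0% of X at 15.0 h, so its Z stands at the x = 0 yield. One Newton step from r = 1 reads that yield back as an effective r of 1.08, against the start ratio of 5.30 in north-east, a factor of 4.91. The activation energy of X → Z is 107 kJ mol⁻¹, higher than the 53.0 kJ mol⁻¹ of the pair step.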